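Keep two clocks apart.

| setting | noon | winter | oak | cedar | elm | larch |
|---|---|---|---|---|---|---|
| first end groups | 0.010 M | 0.020 M | 0.010 M | 0.010 M | 0.010 M | 0.010 M (fed, over 3.20 h) |
| second end groups | 1.1 equiv | 1.1 equiv | 1.10 equiv | 1.10 equiv (fed, over 3.20 h) | 1.10 equiv | 1.10 equiv |
| remark | run made earlier | run made earlier | a single well-mixed tank run continuously and read at steady state, 4.0 h in it on average | all but second end groups at the start; second end groups goes in evenly over 3.20 h, the run ends at 4.0 h | a closed flask charged with all of it at once and left for 4.0 h | all but first end groups at the start; first end groups goes in evenly over 3.20 h, the run ends at 4.0 h |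
| time |  |  |  | 4.0 h | 4.0 h | 4.0 h |

noon run (percent of the first end groups charged)

| time / h | links / % |
|---|---|
| 0.133 | 4.7 |
| 0.333 | 12.3 |
| 0.667 | 21.3 |
| 1.00 | 28.9 |
| 1.33 | 34.0 |
| 2.00 | 41.7 |
| 2.50 | 46.0 |

winter run (percent of the first end groups charged)

| time / min | links / % |
|---|---|
| 4.00 | 5.6 |
| 12.0 | 14.5 |
| 20.0 | 21.0 |
| 30.0 | 29.2 |
| 40.0 | 35.0 |
| 60.0 | 44.2 |
| 80.0 | 51.0 |

(readings scatter by 0.3 percentage points)

- the stated concentrations are those of everything mixed, before any reaction; amounts are the same in each set-up
- the feed brings no volume worth counting
- the earlier runs were made in a closed, stirred flask

- the set-up with the highest amount of links at the outlet or at the end, in percent of the first end groups put in ("none" if the first two lie within 2 percentage points) (oak / cedar / elm / larch / none)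
- amount of links at the outlet or at the end, in percent of the first end groups put in, oak
- amount of links at the outlet or at the end, in percent of the first end groups put in, cedar
- amount of links at the outlet or at the end, in percent of the first end groups put in, elm
- amount of links at the outlet or at the end, in percent of the first end groups put in, larch

Start from a pair of readings. The winter flask holds twice the noon [first end groups], so its reading at 60.0 min has the same [first end groups]·t as noon's at 2.00 h, and a plain second-order joining would give both the same links. Yet winter reads 44.2 % and noon 41.7 %, so you take the gap as a small correction to that joining: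

slip = ln(winter links / noon links) / (noon time − winter time) = 0.0582 h⁻¹

This slip is the fractional loss of links per extra hour at equal [first end groups]·t, a value read from readings and carrying their scatter.

Elm is noon left longer, which gives you two extremes. In one, elm stops at noon's last 46.0 %, your low end, since noon was still climbing there, up from 41.7 % at 2.00 h. In the other, nothing slips, and you ignore the excess of second end groups, charged at 1.10 equiv, over first end groups, the limiting reagent:

bare links at noon's 2.00 h = 46.8 %, so κ = 0.441 h⁻¹

no slip at 4.0 h: κt/(1+κt) = 63.8 %

I put elm between them, at the top value times exp(−slip·t):

my elm = 50.5 %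

The forecast differs from my figure, giving elm 53 %, oak 40.9 %, cedar 43.9 % and larch 43.7 %, with elm best: “Dosing keeps the concentration product low.”

The flask gives oak 38.1 %, cedar 41.8 %, elm 53.3 % and larch 43.5 %, so elm is best.

    first end groups + second end groups → links + released group (k = 38.0 M⁻¹ h⁻¹)
    links ⇌ isomer of the product (K = 1.40, k = 0.0580 h⁻¹)
    first end groups ⇌ dormant form (K = 2.20, k = 0.0440 h⁻¹)

In elm, first end groups and second end groups joined into links (half-life of first end groups by this step alone 1.7 h, the other concentrations as charged) while links passed to isomer of the product (half-life of links, forward step alone, 12 h) and first end groups to dormant form (half-life of first end groups, forward step alone, 16 h), and at 4.0 h elm held 29.6 % first end groups and 8.15 % isomer of the product, in percent of the first end groups charged. The slip's 50.5 % lies 2.8 percentage points under elm. For the winter charge at 4.0 h, the slip with κ scaled to that charge gives 61.7 %, and the flask stands at 65.7 %. After 40.0 h, larch stands at 39.3 %, elm at 39.1 % and cedar at 38.3 %, so these three lie inside the 2 points margin.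

(The readings are simulated from invented constants, and the scatter is random.)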